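**Retrosynthetic overview**
1. Target ⇒ 10‑membered C10 ketone: the last C–C bond (C10–C14) comes from a hydroxyl‑directed MeTi(O‑i‑Pr)3 addition.
2. Cyclodecenone ⇒ cis‑fused decalin bis‑epoxy carbinol: a bromide‑relay Grob ring expansion cleaves the ring‑fusion bond C5–C10 and creates C10=O, the (Z)‑C4=C5 alkene and 3‑OH at once; angelate and exo‑methylene are already in place.
3. Bis‑epoxide ⇒ cyclohexadienol (singlet oxygen, then Co(TPP)); diene ⇒ enone (α′‑methylation, enol triflate, Pd/formate reduction).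
4. Tricyclic enone‑lactone ⇒ acyclic quinol aldehyde: an SmI2 ketyl–dienone cyclization closes ring B and the cis γ‑lactone together; C7/C8 come from a D‑proline cross‑aldol.
5. Ring order: ring A (the carbocycle of p‑benzoquinone) → ring B + lactone → ring expansion to the cyclodecene. Building blocks: p‑benzoquinone, allyl bromide, methyl 4‑oxobutanoate, angelic acid.

Assumption (numbering and face labels): germacrane/eudesmane numbering is used throughout (C1–C10 ring carbons, C11–C13 lactone carbons, C14 on C10, C15 on C4; the decalins carry the extra C5–C10 bond); β is the face of the C6 lactone oxygen, α the opposite face.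

**Step 1**
Reactants: 1 p‑benzoquinone; 2 allyl bromide
Product: 4 4‑allyl‑4‑hydroxycyclohexa‑2,5‑dien‑1‑one, via allylindium sesquibromide 3 (not isolated)
Conditions: 2, In powder, DMF, rt, 1 h; then 1, −45 → 0 °C; aq. NH4Cl
Reagents that add atoms: none
Why: Barbier‑type 1,2‑allylation of one quinone carbonyl by the allylindium reagent gives the p‑quinol (kept cold to avoid oxy‑Cope and dienone–phenol rearrangement); its carbinol carbon becomes C10 and no stereocentre is formed.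

**Step 2**
Reactants: 4 4‑allyl‑4‑hydroxycyclohexa‑2,5‑dien‑1‑one
Product: 6 2‑(1‑hydroxy‑4‑oxocyclohexa‑2,5‑dien‑1‑yl)acetaldehyde, via secondary ozonide 5 (not isolated)
Conditions: O3, CH2Cl2, −78 °C (stopped at first blue colour); then PPh3, −78 °C → rt
Reagents that add atoms: ozone, [O-][O+]=O
Why: Ozonolysis with reductive work‑up; the electron‑rich terminal alkene reacts far faster than the electron‑poor dienone C=C bonds.

**Step 3**
Reactants: 6 2‑(1‑hydroxy‑4‑oxocyclohexa‑2,5‑dien‑1‑yl)acetaldehyde; 7 methyl 4‑oxobutanoate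
Product: 9 methyl (3R,4R)‑4‑[(tert‑butyldimethylsilyl)oxy]‑3‑formyl‑5‑(1‑hydroxy‑4‑oxocyclohexa‑2,5‑dien‑1‑yl)pentanoate, via aldol adduct 8 (not isolated)
Conditions: D‑proline (20 mol%), DMF, 4 °C, 7 (2 equiv) added over 24 h; then imidazole, TBSCl, 0 °C → rt
Reagents that add atoms: tert‑butyldimethylsilyl chloride, CC(C)(C)[Si](C)(C)Cl
Why: Proline‑catalysed direct cross‑aldol (enamine of 7, hydrogen‑bonded Houk–List transition state) gives the anti adduct and sets C7 (R) and C8 (R); the hindered aldehyde 6 acts only as acceptor, and silylation in the same flask stops oxa‑Michael closure of the new hydroxyl onto the dienone.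

**Step 4**
Reactants: 9 TBS‑protected aldol aldehyde
Product: 11 (5S,6R,7S,8R,10R)‑8‑[(tert‑butyldimethylsilyl)oxy]‑10‑hydroxy‑3‑oxo‑13,14,15‑trinoreudesm‑1‑en‑12,6‑olide (cis‑decalin, cis γ‑lactone; H‑5, 10‑OH, O‑6, C‑11 and O‑8 all β), via hydroxy ester 10 (not isolated)
Conditions: SmI2 (2.2 equiv), t‑BuOH (2 equiv), THF, −78 → 0 °C; aq. NH4Cl; then PPTS (10 mol%), CH2Cl2, rt
Reagents that add atoms: none
Why: SmI2 ketyl–olefin reductive cyclization (6‑exo) onto one diastereotopic enone arm through a chair in which OTBS and the ketyl oxygen are equatorial and the CH2CO2Me arm axial sets C5, C6 and C10 (cis ring fusion, O‑6 cis to the C7 arm), and the cis 6‑hydroxy ester then lactonizes.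

**Step 5**
Reactants: 11 tricyclic enone‑lactone
Product: 12 (4R,5S,6R,7S,8R,10R)‑8‑[(tert‑butyldimethylsilyl)oxy]‑10‑hydroxy‑3‑oxo‑13,14‑dinoreudesm‑1‑en‑12,6‑olide (4β‑methyl)
Conditions: LiN(SiMe3)2 (2.2 equiv), THF, −78 °C; MeI (1.2 equiv), −78 → −30 °C
Reagents that add atoms: iodomethane, CI
Why: α′‑Alkylation of the cross‑conjugated ketone enolate (C4 is the only enolizable ketone position and is more acidic than the lactone α‑CH2); the methyl enters from the convex face, and this centre is erased in step 6.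

**Step 6**
Reactants: 12 C4‑methyl enone
Product: 13 (5S,6R,7S,8R,10R)‑8‑[(tert‑butyldimethylsilyl)oxy]‑10‑hydroxy‑3‑{[(trifluoromethyl)sulfonyl]oxy}‑13,14‑dinoreudesma‑1,3‑dien‑12,6‑olide
Conditions: KN(SiMe3)2 (2.3 equiv), THF, −78 → −40 °C; PhNTf2 (1.2 equiv), −78 → −40 °C
Reagents that add atoms: N‑phenylbis(trifluoromethanesulfonimide), O=S(=O)(N(c1ccccc1)S(=O)(=O)C(F)(F)F)C(F)(F)F
Why: Regiospecific enolate O‑triflation (only C4–H can be removed on the ketone) gives the cross‑conjugated dienyl triflate.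

**Step 7**
Reactants: 13 dienyl triflate
Product: 14 (5S,6R,7S,8R,10R)‑8‑[(tert‑butyldimethylsilyl)oxy]‑10‑hydroxy‑13,14‑dinoreudesma‑1,3‑dien‑12,6‑olide
Conditions: Pd(OAc)2 (5 mol%), PPh3 (10 mol%), HCO2H (2 equiv), n‑Bu3N (3 equiv), DMF, 45 °C
Reagents that add atoms: none
Why: Palladium‑catalysed formate reduction of an enol triflate (oxidative addition, formate decarboxylation, C–H reductive elimination) under an amine buffer that keeps the acid‑sensitive dienol from aromatizing.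

**Step 8**
Reactants: 14 cyclohexadienol
Product: 16 (1R,2S,3S,4R,5S,6R,7S,8R,10S)‑8‑[(tert‑butyldimethylsilyl)oxy]‑1,2:3,4‑diepoxy‑10‑hydroxy‑13,14‑dinoreudesman‑12,6‑olide (both oxirane oxygens β, 4α‑methyl), via endoperoxide 15 (not isolated)
Conditions: O2, tetraphenylporphyrin (1 mol%), visible light, CH2Cl2, −40 °C; then Co(TPP) (cobalt 5,10,15,20‑tetraphenylporphyrinate, 5 mol%), −40 → 20 °C
Reagents that add atoms: dioxygen, O=O
Why: [4+2] photooxygenation by singlet oxygen on the convex face syn to 10‑OH, then cobalt‑porphyrin‑catalysed endoperoxide‑to‑syn‑bis‑epoxide isomerization, puts both oxirane oxygens (C1–C4) on the face of the former peroxide bridge.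

**Step 9**
Reactants: 16 bis‑epoxy lactone
Product: 19 (1R,2S,3S,4R,5S,6R,7S,8R,10S)‑8‑[(tert‑butyldimethylsilyl)oxy]‑1,2:3,4‑diepoxy‑10‑hydroxy‑14‑noreudesm‑11(13)‑en‑12,6‑olide, via Mannich base 17 (not isolated), via ammonium iodide 18 (not isolated)
Conditions: LiN(i‑Pr)2 (2.3 equiv), THF, −78 °C; CH2=NMe2+ I−, −78 → 0 °C; then MeI, MeOH, rt; then NaHCO3 (aq)/EtOAc, rt
Reagents that add atoms: N,N‑dimethylmethyleneiminium iodide, C=[N+](C)C.[I-]
Why: Eschenmoser methylenation (Mannich reaction of the lactone enolate, quaternization, E1cB elimination) builds the α‑methylene lactone; the 10‑alkoxide is cis to the neighbouring epoxide and so cannot undergo Payne rearrangement.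

**Step 10**
Reactants: 19 silyl ether
Product: 20 (1R,2S,3S,4R,5S,6R,7R,8R,10S)‑1,2:3,4‑diepoxy‑8,10‑dihydroxy‑14‑noreudesm‑11(13)‑en‑12,6‑olide
Conditions: n‑Bu4NF/AcOH (1:1, 3 equiv), THF, 0 °C → rt
Reagents that add atoms: none
Why: Fluoride cleavage of the silyl ether, buffered with AcOH so that the freed 8‑hydroxyl neither translactonizes nor adds to the methylene lactone.

**Step 11**
Reactants: 20 diol; 21 angelic acid
Product: 23 (1R,2S,3S,4R,5S,6R,7R,8R,10S)‑8‑angeloyloxy‑1,2:3,4‑diepoxy‑10‑hydroxy‑14‑noreudesm‑11(13)‑en‑12,6‑olide, via mixed anhydride 22 (not isolated)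
Conditions: 21, 2,4,6‑trichlorobenzoyl chloride, Et3N, toluene, rt; then 20, DMAP, toluene, 40 °C
Reagents that add atoms: none
Why: Yamaguchi esterification acylates the only secondary hydroxyl (the tertiary 10‑OH is inert) and is the standard way to make angelates without Z→E isomerization.

**Step 12**
Reactants: 23 angelate bis‑epoxy carbinol
Product: 25 (1R,2R,3R,4Z,6S,7R,8R)‑8‑angeloyloxy‑1,2‑epoxy‑3‑hydroxy‑10‑oxo‑14‑norgermacra‑4,11(13)‑dien‑12,6‑olide, via bromohydrin 24 (not isolated)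
Conditions: MgBr2·OEt2 (1.5 equiv), CH2Cl2/Et2O, −40 °C; then KN(SiMe3)2 (1.1 equiv), THF, −78 → −20 °C; aq. NH4Cl
Reagents that add atoms: none
Why: Proposed new method: a bromide‑relay (invertive) epoxy‑alkoxide Grob ring expansion — MgBr2, held by the three β‑oxygens (10‑OH and both oxiranes), opens the trisubstituted epoxide at tertiary C4 with inversion (SN1‑like anti attack of bromide) to the trans‑bromohydrin 24, whose equatorial C4–Br is antiperiplanar to the C5–C10 ring‑fusion bond in the chair–chair conformer that keeps the ring‑B oxygens equatorial; deprotonation of 10‑OH then drives a concerted Grob fragmentation (C10–O− → C10=O, C5–C10 cleaved, C4=C5 formed, Br− expelled) in which C3 and C6 are gauche about C4–C5 and so end cis, giving the (Z)‑alkene, the C10 ketone and free 3‑OH with C1, C2, C3, C6, C7 and C8 untouched, whereas direct use of the epoxide oxygen as nucleofuge is misaligned and would lead to the E isomer; bromide is only a shuttle, so the net change is an isomerization; closest known reactions are the Holton epoxy‑alcohol fragmentation (epoxide as nucleofuge, no inversion), the Wharton–Grob fragmentation of 1,3‑hydroxy halides and sulfonates, and MgBr2 opening of epoxides to bromohydrins.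

**Step 13**
Reactants: 25 cyclodecenone
Product: 26 (1R,2R,3R,4Z,6S,7R,8R,10R)‑8‑angeloyloxy‑1,2‑epoxy‑3,10‑dihydroxygermacra‑4,11(13)‑dien‑12,6‑olide (target CNP0351240.2)
Conditions: MeLi (3 equiv), ClTi(O‑i‑Pr)3 (3 equiv), Et2O, −30 °C; then 25, CH2Cl2/Et2O, −30 → 20 °C; aq. NH4Cl
Reagents that add atoms: methyllithium, [Li]C
Why: Reetz‑type methyltitanium addition is selective for the ketone over lactone, angelate and epoxide, and exchange of one isopropoxide for the 3‑OH (O‑3 and C‑10 are cis across the cis‑epoxide) should deliver the methyl transannularly cis to O‑3, giving the (10R) carbinol.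

**Compound list**
1 | p‑benzoquinone | O=C1C=CC(=O)C=C1 | starting material
2 | allyl bromide | C=CCBr | starting material
3 | allylindium sesquibromide, (C3H5)3In2Br3 | C=CC[In](Br)CC=C.C=CC[In](Br)Br | intermediate
4 | 4‑allyl‑4‑hydroxycyclohexa‑2,5‑dien‑1‑one | C=CCC1(O)C=CC(=O)C=C1 | intermediate
5 | 4‑hydroxy‑4‑[(1,2,4‑trioxolan‑3‑yl)methyl]cyclohexa‑2,5‑dien‑1‑one (secondary ozonide) | O=C1C=CC(O)(CC2OCOO2)C=C1 | intermediate
6 | 2‑(1‑hydroxy‑4‑oxocyclohexa‑2,5‑dien‑1‑yl)acetaldehyde | O=CCC1(O)C=CC(=O)C=C1 | intermediate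
7 | methyl 4‑oxobutanoate | COC(=O)CCC=O | starting material
8 | methyl (3R,4R)‑3‑formyl‑4‑hydroxy‑5‑(1‑hydroxy‑4‑oxocyclohexa‑2,5‑dien‑1‑yl)pentanoate | COC(=O)C[C@@H](C=O)[C@H](O)CC1(O)C=CC(=O)C=C1 | intermediate
9 | methyl (3R,4R)‑4‑[(tert‑butyldimethylsilyl)oxy]‑3‑formyl‑5‑(1‑hydroxy‑4‑oxocyclohexa‑2,5‑dien‑1‑yl)pentanoate | COC(=O)C[C@@H](C=O)[C@H](O[Si](C)(C)C(C)(C)C)CC1(O)C=CC(=O)C=C1 | intermediate
10 | methyl (5S,6R,7S,8R,10R)‑8‑[(tert‑butyldimethylsilyl)oxy]‑6,10‑dihydroxy‑3‑oxo‑13,14,15‑trinoreudesm‑1‑en‑12‑oate | COC(=O)C[C@@H]1[C@H](O[Si](C)(C)C(C)(C)C)C[C@@]2(O)C=CC(=O)C[C@H]2[C@@H]1O | intermediate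
11 | (5S,6R,7S,8R,10R)‑8‑[(tert‑butyldimethylsilyl)oxy]‑10‑hydroxy‑3‑oxo‑13,14,15‑trinoreudesm‑1‑en‑12,6‑olide | O=C1C[C@@H]2[C@H](O[Si](C)(C)C(C)(C)C)C[C@@]3(O)C=CC(=O)C[C@H]3[C@@H]2O1 | intermediate
12 | (4R,5S,6R,7S,8R,10R)‑8‑[(tert‑butyldimethylsilyl)oxy]‑10‑hydroxy‑3‑oxo‑13,14‑dinoreudesm‑1‑en‑12,6‑olide | O=C1C[C@@H]2[C@H](O[Si](C)(C)C(C)(C)C)C[C@@]3(O)C=CC(=O)[C@H](C)[C@H]3[C@@H]2O1 | intermediate
13 | (5S,6R,7S,8R,10R)‑8‑[(tert‑butyldimethylsilyl)oxy]‑10‑hydroxy‑3‑{[(trifluoromethyl)sulfonyl]oxy}‑13,14‑dinoreudesma‑1,3‑dien‑12,6‑olide | O=C1C[C@@H]2[C@H](O[Si](C)(C)C(C)(C)C)C[C@@]3(O)C=CC(OS(=O)(=O)C(F)(F)F)=C(C)[C@H]3[C@@H]2O1 | intermediate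
14 | (5S,6R,7S,8R,10R)‑8‑[(tert‑butyldimethylsilyl)oxy]‑10‑hydroxy‑13,14‑dinoreudesma‑1,3‑dien‑12,6‑olide | O=C1C[C@@H]2[C@H](O[Si](C)(C)C(C)(C)C)C[C@@]3(O)C=CC=C(C)[C@H]3[C@@H]2O1 | intermediate
15 | (1R,4S,5S,6R,7S,8R,10S)‑8‑[(tert‑butyldimethylsilyl)oxy]‑1,4‑epidioxy‑10‑hydroxy‑13,14‑dinoreudesm‑2‑en‑12,6‑olide | O=C1C[C@@H]2[C@H](O[Si](C)(C)C(C)(C)C)C[C@@]3(O)[C@H]4C=C[C@](C)(OO4)[C@H]3[C@@H]2O1 | intermediate
16 | (1R,2S,3S,4R,5S,6R,7S,8R,10S)‑8‑[(tert‑butyldimethylsilyl)oxy]‑1,2:3,4‑diepoxy‑10‑hydroxy‑13,14‑dinoreudesman‑12,6‑olide | O=C1C[C@@H]2[C@H](O[Si](C)(C)C(C)(C)C)C[C@@]3(O)[C@@H]4O[C@@H]4[C@@H]5O[C@]5(C)[C@H]3[C@@H]2O1 | intermediate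
17 | 13‑(dimethylamino) derivative of 16 (C11 epimers): 8‑TBSO‑13‑(dimethylamino)‑1,2:3,4‑diepoxy‑10‑hydroxy‑14‑noreudesman‑12,6‑olide | O=C1C(CN(C)C)[C@@H]2[C@H](O[Si](C)(C)C(C)(C)C)C[C@@]3(O)[C@@H]4O[C@@H]4[C@@H]5O[C@]5(C)[C@H]3[C@@H]2O1 | intermediate
18 | 13‑(trimethylammonio) analogue of 17, iodide salt | O=C1C(C[N+](C)(C)C)[C@@H]2[C@H](O[Si](C)(C)C(C)(C)C)C[C@@]3(O)[C@@H]4O[C@@H]4[C@@H]5O[C@]5(C)[C@H]3[C@@H]2O1.[I-] | intermediate
19 | (1R,2S,3S,4R,5S,6R,7S,8R,10S)‑8‑[(tert‑butyldimethylsilyl)oxy]‑1,2:3,4‑diepoxy‑10‑hydroxy‑14‑noreudesm‑11(13)‑en‑12,6‑olide | O=C1C(=C)[C@@H]2[C@H](O[Si](C)(C)C(C)(C)C)C[C@@]3(O)[C@@H]4O[C@@H]4[C@@H]5O[C@]5(C)[C@H]3[C@@H]2O1 | intermediate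
20 | (1R,2S,3S,4R,5S,6R,7R,8R,10S)‑1,2:3,4‑diepoxy‑8,10‑dihydroxy‑14‑noreudesm‑11(13)‑en‑12,6‑olide | O=C1C(=C)[C@@H]2[C@H](O)C[C@@]3(O)[C@@H]4O[C@@H]4[C@@H]5O[C@]5(C)[C@H]3[C@@H]2O1 | intermediate
21 | angelic acid, (Z)‑2‑methylbut‑2‑enoic acid | C/C=C(/C)C(=O)O | starting material
22 | angelic 2,4,6‑trichlorobenzoic anhydride | C/C=C(/C)C(=O)OC(=O)c1c(Cl)cc(Cl)cc1Cl | intermediate
23 | (1R,2S,3S,4R,5S,6R,7R,8R,10S)‑8‑angeloyloxy‑1,2:3,4‑diepoxy‑10‑hydroxy‑14‑noreudesm‑11(13)‑en‑12,6‑olide | O=C1C(=C)[C@@H]2[C@H](OC(=O)/C(C)=C\C)C[C@@]3(O)[C@@H]4O[C@@H]4[C@@H]5O[C@]5(C)[C@H]3[C@@H]2O1 | intermediate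
24 | (1R,2R,3S,4S,5S,6R,7R,8R,10S)‑8‑angeloyloxy‑4‑bromo‑1,2‑epoxy‑3,10‑dihydroxy‑14‑noreudesm‑11(13)‑en‑12,6‑olide (4α‑Br, 3β‑OH) | O=C1C(=C)[C@@H]2[C@H](OC(=O)/C(C)=C\C)C[C@@]3(O)[C@@H]4O[C@@H]4[C@H](O)[C@@](C)(Br)[C@H]3[C@@H]2O1 | intermediate
25 | (1R,2R,3R,4Z,6S,7R,8R)‑8‑angeloyloxy‑1,2‑epoxy‑3‑hydroxy‑10‑oxo‑14‑norgermacra‑4,11(13)‑dien‑12,6‑olide | C=C1C(=O)O[C@H]2/C=C(/C)[C@@H](O)[C@H]3O[C@H]3C(=O)C[C@@H](OC(=O)/C(C)=C\C)[C@@H]12 | intermediate
26 | (1R,2R,3R,4Z,6S,7R,8R,10R)‑8‑angeloyloxy‑1,2‑epoxy‑3,10‑dihydroxygermacra‑4,11(13)‑dien‑12,6‑olide | C=C1C(=O)O[C@H]2/C=C(/C)[C@@H](O)[C@H]3O[C@H]3[C@](C)(O)C[C@@H](OC(=O)/C(C)=C\C)[C@@H]12 | target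

**Totals**
Total step count: 13. Longest linear sequence: 13 steps (1 → 26).

**Three steps most likely to fail**

Step 4 (SmI2 cyclization). The quinol dienone may take up the electrons before the aldehyde does; this would lose the tertiary hydroxyl (aromatization) or over‑reduce the remaining enone. The fallback replaces the reductive ketyl coupling by a redox‑neutral acyl‑anion closure. It sets out from 9: an intramolecular Stetter reaction (6,7‑dihydro‑2‑mesityl‑5H‑pyrrolo[2,1‑c][1,2,4]triazolium chloride 20 mol%, DBU, toluene, rt) closes ring B through the same chair to the cis‑fused diketone ester F1. NaBH4 in MeOH/CH2Cl2 at −78 °C then reduces the saturated C6 ketone ahead of the enone, axial hydride giving the equatorial 6‑alcohol. This is hydroxy ester 10, where the route is rejoined (lactonization to 11).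

Step 12 (the new relay fragmentation). Bromide might open the wrong oxirane carbon, the Lewis acid might trigger a hydride shift, or the 8‑angelate might be eliminated once the ketone is formed. The fallback uses known chemistry with the nucleofuge installed and isolated separately. It sets out from 23: TiCl4 (CH2Cl2, −78 °C) opens the trisubstituted epoxide at C4 with inversion to the chlorohydrin F2. TESCl/imidazole masks the C3 hydroxyl as its triethylsilyl ether F3, so the epoxide cannot re‑close. KN(SiMe3)2 (THF, −78 → 0 °C) then effects a classical Wharton–Grob fragmentation of the γ‑chloro alkoxide to the silylated cyclodecenone F4. HF·pyridine in THF removes the silyl group and returns the route to 25.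

Step 13 (methyl addition at C10). The directed transfer may be slow or unselective in the ten‑membered ring. The fallback removes the directing group and relies on polar Felkin–Anh (Cornforth) control instead. It sets out from 25: TBSOTf/2,6‑lutidine gives the silylated ketone F5. MeLi/CeCl3 (THF, −78 °C) should then add from the face away from the silyloxy group, with the C10=O and C1–O dipoles opposed, to give the silylated carbinol F6. n‑Bu4NF/AcOH then gives 26.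

**Further compounds**
F1 | step 4 | methyl (5R,7R,8R,10R)‑8‑[(tert‑butyldimethylsilyl)oxy]‑10‑hydroxy‑3,6‑dioxo‑13,14,15‑trinoreudesm‑1‑en‑12‑oate | COC(=O)C[C@@H]1[C@H](O[Si](C)(C)C(C)(C)C)C[C@@]2(O)C=CC(=O)C[C@H]2C1=O
F2 | step 12 | (1R,2R,3S,4S,5S,6R,7R,8R,10S)‑8‑angeloyloxy‑4‑chloro‑1,2‑epoxy‑3,10‑dihydroxy‑14‑noreudesm‑11(13)‑en‑12,6‑olide | O=C1C(=C)[C@@H]2[C@H](OC(=O)/C(C)=C\C)C[C@@]3(O)[C@@H]4O[C@@H]4[C@H](O)[C@@](C)(Cl)[C@H]3[C@@H]2O1
F3 | step 12 | 3‑O‑triethylsilyl ether of F2 | O=C1C(=C)[C@@H]2[C@H](OC(=O)/C(C)=C\C)C[C@@]3(O)[C@@H]4O[C@@H]4[C@H](O[Si](CC)(CC)CC)[C@@](C)(Cl)[C@H]3[C@@H]2O1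
F4 | step 12 | 3‑O‑triethylsilyl ether of 25 | C=C1C(=O)O[C@H]2/C=C(/C)[C@@H](O[Si](CC)(CC)CC)[C@H]3O[C@H]3C(=O)C[C@@H](OC(=O)/C(C)=C\C)[C@@H]12
F5 | step 13 | 3‑O‑(tert‑butyldimethylsilyl) ether of 25 | C=C1C(=O)O[C@H]2/C=C(/C)[C@@H](O[Si](C)(C)C(C)(C)C)[C@H]3O[C@H]3C(=O)C[C@@H](OC(=O)/C(C)=C\C)[C@@H]12
F6 | step 13 | 3‑O‑(tert‑butyldimethylsilyl) ether of 26 | C=C1C(=O)O[C@H]2/C=C(/C)[C@@H](O[Si](C)(C)C(C)(C)C)[C@H]3O[C@H]3[C@](C)(O)C[C@@H](OC(=O)/C(C)=C\C)[C@@H]12
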